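**Retrosynthetic overview**
1. Structural feature: in quinone rings A and B the ring-linking carbon sits next to the carbon bearing the 2-phenylethyl chain. The four atoms C(CH2CH2Ph)=C–C=C(CH2CH2Ph) across the A–B bond are therefore one conjugated diene shared by both rings. The other four carbons of each ring (C=O, C–CH3, C–OH, C=O) are a squaric-acid C4 unit.
2. Target ⇒ bis(isopropoxyquinone) ⇒ bis(hydroquinone). Cutting, in each ring, the bond between the linking carbon and the carbonyl carbon next to C–CH3 gives a diene with a 4-hydroxycyclobutenone on each terminus.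
3. That diene ⇒ twofold 1,2-addition of a cis,cis-1,4-dilithiodiene to 3-isopropoxy-4-methylcyclobutenedione (from diisopropyl squarate and MeLi).
4. Dilithiodiene ⇒ 2,5-disubstituted tellurophene ⇒ 1,3-diyne ⇒ Glaser–Hay dimerisation of 4-phenyl-1-butyne, which already makes the future A–B bond.
5. Ring order: the tellurophene is temporary (made, then cleaved). The two purchased four-membered rings are attached next. Rings A and B are closed together in one thermolysis and then oxidised.

Key step: step 6

Assumption: the structure defines no configuration for the hindered A–B axis, so no axial control is sought and the product is taken as the unresolved form.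

Step 1
Reactants: 1 4-phenyl-1-butyne (two molecules)
Product: 2 1,8-diphenylocta-3,5-diyne
Conditions: CuCl (10 mol %), TMEDA (20 mol %), O2 (1 atm), acetone, rt
Reagents that add atoms: none
Why: Glaser–Hay oxidative homocoupling through copper acetylides joins the two terminal sp carbons, creating the C–C bond that later becomes the A–B bond, and the phenethyl chain is inert to it.

Step 2
Reactants: 2 1,8-diphenylocta-3,5-diyne
Product: 3 2,5-bis(2-phenylethyl)tellurophene
Conditions: Te, NaBH4, EtOH–H2O (degassed), reflux; then 2, THF, reflux
Reagents that add atoms: tellurium, [Te] (delivered as Na2Te)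
Why: telluride adds as a soft nucleophile in anti fashion to an outer alkyne carbon of the conjugated diyne and the resulting cis-enynyl tellurolate closes onto the second alkyne, which is the established tellurophene synthesis from 1,3-diynes and locks both alkenes in the cis,cis arrangement.

Step 3
Reactants: 4 diisopropyl squarate; 5 methyllithium
Product: 6 4-hydroxy-4-methyl-2,3-di(propan-2-yloxy)cyclobut-2-en-1-one (racemic)
Conditions: THF, −78 °C; aq NH4Cl
Reagents that add atoms: methyllithium (5), [Li]C
Why: organolithium 1,2-addition to one of the two equivalent squarate carbonyls should stop at the mono-adduct at low temperature, and the new carbinol centre is racemic and is removed in step 4.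

Step 4
Reactants: 6 4-hydroxy-4-methyl-2,3-di(propan-2-yloxy)cyclobut-2-en-1-one
Product: 7 3-isopropoxy-4-methylcyclobut-3-ene-1,2-dione
Conditions: conc. HCl (cat.), CH2Cl2, rt
Reagents that add atoms: none
Why: acid ionises the tertiary allylic alcohol to an alkoxy-stabilised cyclobutenyl cation, which takes up the released water at the distal alkoxy carbon and expels propan-2-ol, the standard conversion of squarate adducts into 3-alkoxy-4-alkylcyclobutenediones.

Step 5
Reactants: 3 2,5-bis(2-phenylethyl)tellurophene; 7 3-isopropoxy-4-methylcyclobut-3-ene-1,2-dione (two molecules incorporated)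
Product: 9 (3Z,5Z)-1,8-diphenylocta-3,5-diene-3,6-diyl-bis(4-hydroxy-3-isopropoxy-2-methylcyclobut-2-en-1-one) as a meso/dl mixture, via cis-cis dilithiodiene 8 (not isolated)
Conditions: n-BuLi (2.0 equiv), THF, −78 °C; cannulated into 7 (4 equiv), THF, −90 °C; aq NH4Cl, −78 °C
Reagents that add atoms: n-butyllithium, [Li]CCCC (supplies the lithium atoms of 8; none of its atoms stay in 9)
Why: tellurium–lithium exchange of vinylic tellurides is fast and retains geometry, so cleavage of 3 should give 8 with each C–Li bond cis to the neighbouring alkene; alkenyllithiums add 1,2 to the carbonyl of 7 next to the alkoxy-bearing carbon because the other carbonyl is deactivated as a vinylogous ester; inverse addition into cold excess 7 steers the second C–Li bond to fresh dione rather than to the weaker carbonyl of the ring already attached; the two carbinol centres form without control and are erased in step 6.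

Step 6
Reactants: 9 bis(4-hydroxycyclobutenonyl)diene
Product: 13 3,3'-dimethyl-6,6'-bis(2-phenylethyl)-4,4'-di(propan-2-yloxy)biphenyl-2,2',5,5'-tetrol, via first dienylketene 10 (not isolated), via half-expanded hydroquinone-cyclobutenone 11 (not isolated), via second dienylketene 12 (not isolated)
Conditions: PhMe (degassed, 0.01 M), 110 °C, Ar
Reagents that add atoms: none
Why: Proposed new method: heating should open each 4-hydroxycyclobutenone by conrotatory 4π cleavage of the C(=O)–C(OH) ring bond, the hydroxyl donor turning outward so that the alkenyl arm ends up cis to the new ketene (10, later 12). Each six-membered carbocycle is then closed by a 6π-electrocyclisation that bonds the ketene carbon to the inner CH carbon of the diene, and enolisation of the keto tautomer aromatises it; one ring forms first (11), the other follows in the same pot, and the central single bond of the diene is left as the aryl–aryl bond. The closest known reaction type is the thermal ring expansion of 4-alkenyl-4-hydroxycyclobutenones to hydroquinones (Moore rearrangement); what has not been shown is its twofold use on one conjugated diene in which each accepting carbon carries the other half as a cis substituent. No stereocentre is created: the two carbinol centres and both alkene geometries disappear on aromatisation, and the new axis is not defined in the target. The step needs inward rotation of the alkenyl group, which the outward preference of the hydroxyl secures, and 6π rather than 8π closure, which is favoured because the far diene terminus is fully substituted with a quaternary carbinol carbon pointing inward, because an eight-membered trienone could reopen whereas enolisation drains the 6π channel irreversibly, and because the 8π option vanishes once the first ring is aromatic. The sp ketene terminus bears no inward substituent, so the cis group on the accepting carbon should cost far less than in an all-carbon triene, and high dilution limits capture of the ketenes by phenols already formed.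

Step 7
Reactants: 13 biaryl bis(hydroquinone) diisopropyl ether (crude)
Product: 14 5,5'-diisopropoxy-6,6'-dimethyl-3,3'-bis(2-phenylethyl)-2,2'-bi(1,4-benzoquinone)
Conditions: Ag2O, Et2O, rt
Reagents that add atoms: none
Why: hydroquinone-to-quinone oxidation with Ag2O is neutral and mild, leaves the ethers and the CH2 groups untouched, and the fully substituted rings offer no position for conjugate addition.

Step 8
Reactants: 14 bis(isopropoxyquinone)
Product: 15 5,5'-dihydroxy-6,6'-dimethyl-3,3'-bis(2-phenylethyl)-2,2'-bi(1,4-benzoquinone) (CNP0136737.0)
Conditions: BCl3, CH2Cl2, −78 to 0 °C; H2O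
Reagents that add atoms: none
Why: Lewis-acid dealkylation of isopropyl ethers, in which BCl3 binds the adjacent carbonyl and ether oxygens and chloride cleaves the secondary alkyl–oxygen bond, should free both vinylogous acids without base that could tautomerise the alkylquinones to quinone methides.

**Compound list**
1 | 4-phenyl-1-butyne | C#CCCc1ccccc1 | starting material
2 | 1,8-diphenylocta-3,5-diyne | C(Cc1ccccc1)C#CC#CCCc1ccccc1 | intermediate
3 | 2,5-bis(2-phenylethyl)tellurophene | C1(CCc2ccccc2)=CC=C(CCc2ccccc2)[Te]1 | intermediate
4 | diisopropyl squarate | CC(C)OC1=C(OC(C)C)C(=O)C1=O | starting material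
5 | methyllithium | [Li]C | starting material
6 | 4-hydroxy-4-methyl-2,3-di(propan-2-yloxy)cyclobut-2-en-1-one (racemic) | CC1(O)C(OC(C)C)=C(OC(C)C)C1=O | intermediate
7 | 3-isopropoxy-4-methylcyclobut-3-ene-1,2-dione | CC1=C(OC(C)C)C(=O)C1=O | intermediate
8 | 3,6-dilithio-1,8-diphenylocta-3,5-diene, each Li cis to the other C=C (not isolated) | [Li]/C(CCc1ccccc1)=C\C=C(/[Li])CCc1ccccc1 | intermediate
9 | bis(4-hydroxy-3-isopropoxy-2-methyl-4-cyclobutenonyl)diene, each ring carbon cis to the other C=C, meso/dl at the carbinols | O=C1C(C)=C(OC(C)C)C1(O)/C(CCc1ccccc1)=C\C=C(/C1(O)C(OC(C)C)=C(C)C1=O)CCc1ccccc1 | intermediate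
10 | first dienylketene, hydroxyl trans and alkenyl arm cis to the ketenyl carbon (not isolated) | O=C=C(C)/C(OC(C)C)=C(/O)\C(CCc1ccccc1)=C/C=C(\C1(O)C(OC(C)C)=C(C)C1=O)CCc1ccccc1 | intermediate
11 | half-expanded compound: hydroquinone ring joined through a cis alkene to the remaining 4-hydroxycyclobutenone (not isolated) | Cc1c(O)c(/C=C(\C2(O)C(OC(C)C)=C(C)C2=O)CCc2ccccc2)c(CCc2ccccc2)c(O)c1OC(C)C | intermediate
12 | second dienylketene carrying the finished hydroquinone ring (not isolated) | O=C=C(C)/C(OC(C)C)=C(/O)\C(CCc1ccccc1)=C/c1c(O)c(C)c(OC(C)C)c(O)c1CCc1ccccc1 | intermediate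
13 | 3,3'-dimethyl-6,6'-bis(2-phenylethyl)-4,4'-di(propan-2-yloxy)biphenyl-2,2',5,5'-tetrol | Cc1c(O)c(c(CCc2ccccc2)c(O)c1OC(C)C)-c1c(CCc2ccccc2)c(O)c(OC(C)C)c(C)c1O | intermediate
14 | 5,5'-diisopropoxy-6,6'-dimethyl-3,3'-bis(2-phenylethyl)-2,2'-bi(1,4-benzoquinone) | CC1=C(OC(C)C)C(=O)C(CCc2ccccc2)=C(C2=C(CCc3ccccc3)C(=O)C(OC(C)C)=C(C)C2=O)C1=O | intermediate
15 | 5,5'-dihydroxy-6,6'-dimethyl-3,3'-bis(2-phenylethyl)-2,2'-bi(1,4-benzoquinone), CNP0136737.0 | CC1=C(O)C(=O)C(CCc2ccccc2)=C(C2=C(CCc3ccccc3)C(=O)C(O)=C(C)C2=O)C1=O | target

Total step count: 8. Longest linear sequence: 6 steps (steps 1, 2, 5, 6, 7, 8; the squarate branch through steps 3, 4, 5, 6, 7, 8 is equally long).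

**Steps most likely to fail**

1. Step 6.
   - What may go wrong:
     - the first ketene may close in the 8π mode along the cis,cis-diene;
     - the 6π closure may be slowed by the cis substituent on the accepting carbon, so that ketene capture by phenols or ketene dimerisation takes over;
     - the second expansion may stall because of crowding around the emerging tetra-ortho-substituted axis.
   - Fallback (known chemistry): each ring is built separately by the same ring expansion on a simple alkene, and the axis is made afterwards by Ullmann coupling. It sets out from 1 and 7 and rejoins at 14. Bromoboration–protonolysis of 1 (B-bromo-9-borabicyclo[3.3.1]nonane, CH2Cl2, then AcOH) gives 2-bromo-4-phenylbut-1-ene F1. Bromine–lithium exchange with t-BuLi gives 2-lithio-4-phenylbut-1-ene F2, which adds to 7 to give the monomeric 4-alkenyl-4-hydroxycyclobutenone F3. Thermolysis in toluene gives 2-methyl-5-(2-phenylethyl)-3-(propan-2-yloxy)benzene-1,4-diol F4, and Me2SO4/K2CO3 gives its dimethyl ether F5. Iodination of the only free position of the electron-rich ring (NIS, cat. TFA) gives the aryl iodide F6. Ullmann homocoupling with activated copper powder in hot DMF gives the biaryl tetramethyl ether F7. Oxidative demethylation with (NH4)2Ce(NO3)6 in MeCN–H2O gives 14.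

2. Step 5.
   - What may go wrong:
     - after the first addition the remaining C–Li bond, held nearby by the cis,cis geometry, may attack the second carbonyl of the same four-membered ring (six-membered annulation) faster than it meets another molecule of 7;
     - proton transfer from the ring methyl group may occur;
     - the exchange may be incomplete.
   - Fallback: that carbonyl is masked before the addition. It sets out from 4 and rejoins at 9. Acetalisation of 4 with 1,2-bis(trimethylsilyloxy)ethane and cat. TMSOTf gives the squarate mono(ethylene acetal) F8. MeLi at −78 °C gives the carbinol F9. Trifluoroacetic anhydride followed by aqueous NaHCO3 transposes it, with loss of one isopropoxy group, to 3-methyl-2-(propan-2-yloxy)-5,8-dioxaspiro[3.4]oct-2-en-1-one F10, whose only carbonyl is the one next to the alkoxy-bearing carbon. Dilithiodiene 8, made from 3 as in step 5, adds twice to F10 to give the bis(acetal) diol F11, in which no carbonyl is left for ring closure. Cold dilute H2SO4 in THF then hydrolyses the acetals, whose ionisation is assisted by the vinylogous isopropoxy group, to give 9.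

3. Step 2.
   - What may go wrong:
     - nucleophilic addition of telluride to an unactivated dialkyl diyne may be sluggish and stop at the enyne stage;
     - the hot basic medium may cause prototropic isomerisation of the propargylic CH2 groups;
     - the telluride may be oxidised by adventitious air.
   - Fallback: the polar addition is replaced by a radical twofold hydrostannation. It sets out from 2 and rejoins at 8. Bu2SnH2 with AIBN in hot benzene adds across the diyne, tin going to the outer carbons, to give 1,1-dibutyl-2,5-bis(2-phenylethyl)stannole F12. Tin–lithium exchange with two equivalents of n-BuLi in THF at −78 °C gives 8.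

**Further compounds**
F1 | step 6 | 2-bromo-4-phenylbut-1-ene | C=C(Br)CCc1ccccc1
F2 | step 6 | 2-lithio-4-phenylbut-1-ene | [Li]C(=C)CCc1ccccc1
F3 | step 6 | 4-hydroxy-3-isopropoxy-2-methyl-4-(4-phenylbut-1-en-2-yl)cyclobut-2-en-1-one (racemic) | O=C1C(C)=C(OC(C)C)C1(O)C(=C)CCc1ccccc1
F4 | step 6 | 2-methyl-5-(2-phenylethyl)-3-(propan-2-yloxy)benzene-1,4-diol | Cc1c(O)cc(CCc2ccccc2)c(O)c1OC(C)C
F5 | step 6 | 1,4-dimethoxy-2-methyl-5-(2-phenylethyl)-3-(propan-2-yloxy)benzene | Cc1c(OC)cc(CCc2ccccc2)c(OC)c1OC(C)C
F6 | step 6 | 1-iodo-2,5-dimethoxy-3-methyl-6-(2-phenylethyl)-4-(propan-2-yloxy)benzene | Cc1c(OC)c(I)c(CCc2ccccc2)c(OC)c1OC(C)C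
F7 | step 6 | 2,2',5,5'-tetramethoxy-3,3'-dimethyl-6,6'-bis(2-phenylethyl)-4,4'-di(propan-2-yloxy)biphenyl | Cc1c(OC)c(c(CCc2ccccc2)c(OC)c1OC(C)C)-c1c(CCc2ccccc2)c(OC)c(OC(C)C)c(C)c1OC
F8 | step 5 | 2,3-di(propan-2-yloxy)-5,8-dioxaspiro[3.4]oct-2-en-1-one | O=C1C(OC(C)C)=C(OC(C)C)C12OCCO2
F9 | step 5 | 1-methyl-2,3-di(propan-2-yloxy)-5,8-dioxaspiro[3.4]oct-2-en-1-ol (racemic) | CC1(O)C(OC(C)C)=C(OC(C)C)C12OCCO2
F10 | step 5 | 3-methyl-2-(propan-2-yloxy)-5,8-dioxaspiro[3.4]oct-2-en-1-one | O=C1C(OC(C)C)=C(C)C12OCCO2
F11 | step 5 | bis(ethylene acetal) of 9, same alkene geometry, mixture at the carbinols | OC1(C(OC(C)C)=C(C)C12OCCO2)/C(CCc1ccccc1)=C\C=C(/C1(O)C(OC(C)C)=C(C)C12OCCO2)CCc1ccccc1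
F12 | step 2 | 1,1-dibutyl-2,5-bis(2-phenylethyl)stannole | CCCC[Sn]1(CCCC)C(CCc2ccccc2)=CC=C1CCc1ccccc1
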